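With the rings lettered A (3-methoxyphenyl), B (the phenol carrying the aryloxy group), C (the 1,4-phenylene) and D (3-hydroxyphenyl), the plan treats the CH2CH2 link from C4 of ring C, para to the ether oxygen, to C1 of ring D as a diarylalkyne in reduced form, because each of its carbons sits next to an aromatic sp2 carbon. Propiolic acid supplies these two carbons: in one flask its C–H end is arylated by a ring D iodide and its carboxyl end, with loss of CO2, by a bromide that already contains rings A, B and C with the ring B phenol benzylated. A single hydrogenation then saturates the alkyne and unmasks both phenols.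

Key step: step 5

Remark: (3-methoxybenzyl)triphenylphosphonium chloride is taken as a purchased salt. The Wittig product of step 2 is expected as an E/Z mixture and is carried on unseparated, because step 3 removes the double bond. The target has no stereocentre.

Step 1
Reactants: 1 4-(benzyloxy)-3-hydroxybenzaldehyde; 2 (4-bromophenyl)boronic acid
Product: 3 4-(benzyloxy)-3-(4-bromophenoxy)benzaldehyde
Conditions: Cu(OAc)2, pyridine, 4 Å MS, CH2Cl2, dry air, rt
Reagents that add atoms: none
Why: Chan–Lam–Evans O-arylation, in which the phenoxide and the aryl group transferred from boron meet on copper and reductive elimination from a trivalent copper aryl phenoxide should form the diaryl ether at room temperature, where the aldehyde, the benzyl ether and the C–Br bond are not touched; placing this coupling first spends only cheap material and removes the acidic OH before the ylide chemistry.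

Step 2
Reactants: 3 4-(benzyloxy)-3-(4-bromophenoxy)benzaldehyde; 4 (3-methoxybenzyl)triphenylphosphonium chloride
Product: 6 1-(benzyloxy)-2-(4-bromophenoxy)-4-[2-(3-methoxyphenyl)ethenyl]benzene (E/Z mixture), via benzylidenephosphorane 5 (not isolated)
Conditions: 4, KOtBu, THF, 0 °C; then 3, 0 °C to rt
Reagents that add atoms: none
Why: Wittig olefination, in which the semi-stabilised benzylic ylide 5 adds to the non-enolisable aldehyde and the oxaphosphetane collapses to the stilbene and triphenylphosphine oxide, the alkene geometry being of no consequence for the route.

Step 3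
Reactants: 6 1-(benzyloxy)-2-(4-bromophenoxy)-4-[2-(3-methoxyphenyl)ethenyl]benzene (E/Z mixture)
Product: 7 1-(benzyloxy)-2-(4-bromophenoxy)-4-[2-(3-methoxyphenyl)ethyl]benzene
Conditions: TsNHNH2, NaOAc, DME/H2O, reflux
Reagents that add atoms: none
Why: Diimide reduction, in which HN=NH released from the sulfonyl hydrazide delivers two hydrogens to the C=C bond of either isomer through a cyclic six-centre transition state, so that the aryl bromide and the benzyl ether, both at risk under catalytic hydrogenation, should stay intact.

Step 4
Reactants: 8 3-iodophenol
Product: 9 1-(benzyloxy)-3-iodobenzene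
Conditions: BnBr, K2CO3, acetone, reflux
Reagents that add atoms: benzyl bromide, BrCc1ccccc1
Why: Williamson ether synthesis, in which the phenoxide formed with K2CO3 displaces bromide from benzyl bromide by SN2 without touching the C–I bond, masking the acidic OH with a group that step 6 removes at no extra cost.

Step 5
Reactants: 9 1-(benzyloxy)-3-iodobenzene; 10 propiolic acid; 7 1-(benzyloxy)-2-(4-bromophenoxy)-4-[2-(3-methoxyphenyl)ethyl]benzene
Product: 12 1-(benzyloxy)-2-{4-[(3-benzyloxyphenyl)ethynyl]phenoxy}-4-[2-(3-methoxyphenyl)ethyl]benzene, via arylpropiolic acid 11 (not isolated)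
Conditions: 9, 10, Pd(PPh3)2Cl2 (5 mol %), Ph2P(CH2)4PPh2 (dppb, 10 mol %), DBU, DMSO, rt; then 7, 110 °C
Reagents that add atoms: none
Why: Pd(PPh3)2Cl2 is reduced in the flask to a zerovalent palladium species carrying dppb, which inserts into the C–I bond of 9 at room temperature; DBU removes the acetylenic proton of the propiolate and reductive elimination gives the arylpropiolate 11, a copper-free Sonogashira coupling in which the carboxylate keeps the second alkyne carbon blocked. After 7 is added and the mixture heated, zerovalent palladium inserts into the C–Br bond on ring C, the carboxylate of 11 binds to the resulting arylpalladium bromide and loses CO2 to an aryl(alkynyl)palladium species, and reductive elimination forms the C4(ring C)–C(sp) bond. The closest known reaction type is the one-pot Sonogashira and decarboxylative coupling of propiolic acid with two different aryl halides to unsymmetrical diarylalkynes. No ring is closed and no stereocentre is formed. The step needs each arene on its own alkyne carbon without symmetrical diarylalkynes, which is secured by the room-temperature reactivity of the iodide, by the carboxyl group that holds back the second terminus until heating, by adding 7 only once 9 is consumed, and by using 7 as the limiting component; the C–Br bond is the only site of 7 open to oxidative addition, the diaryl ether, benzyl ethers and methyl ether being inert to palladium and DBU.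

Step 6
Reactants: 12 1-(benzyloxy)-2-{4-[(3-benzyloxyphenyl)ethynyl]phenoxy}-4-[2-(3-methoxyphenyl)ethyl]benzene
Product: 13 2-{4-[2-(3-hydroxyphenyl)ethyl]phenoxy}-4-[2-(3-methoxyphenyl)ethyl]phenol
Conditions: H2 (1 atm), 10 % Pd/C, EtOAc/MeOH, rt
Reagents that add atoms: none
Why: Heterogeneous catalytic hydrogenation and hydrogenolysis, in which Pd/C should saturate the diarylalkyne by way of the stilbene and cleave both benzylic C–O bonds to toluene, while the aryl methyl ether and the diaryl ether, which have no benzylic C–O bond, persist.

Compound list
1 | 4-(benzyloxy)-3-hydroxybenzaldehyde | O=Cc1ccc(OCc2ccccc2)c(O)c1 | starting material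
2 | (4-bromophenyl)boronic acid | OB(O)c1ccc(Br)cc1 | starting material
3 | 4-(benzyloxy)-3-(4-bromophenoxy)benzaldehyde | O=Cc1ccc(OCc2ccccc2)c(Oc2ccc(Br)cc2)c1 | intermediate
4 | (3-methoxybenzyl)triphenylphosphonium chloride | COc1cccc(C[P+](c2ccccc2)(c2ccccc2)c2ccccc2)c1.[Cl-] | starting material
5 | (3-methoxybenzylidene)triphenylphosphorane | COc1cccc(C=P(c2ccccc2)(c2ccccc2)c2ccccc2)c1 | intermediate (not isolated)
6 | 1-(benzyloxy)-2-(4-bromophenoxy)-4-[2-(3-methoxyphenyl)ethenyl]benzene, E/Z mixture, double-bond geometry left undefined | COc1cccc(C=Cc2ccc(OCc3ccccc3)c(Oc3ccc(Br)cc3)c2)c1 | intermediate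
7 | 1-(benzyloxy)-2-(4-bromophenoxy)-4-[2-(3-methoxyphenyl)ethyl]benzene | COc1cccc(CCc2ccc(OCc3ccccc3)c(Oc3ccc(Br)cc3)c2)c1 | intermediate
8 | 3-iodophenol | Oc1cccc(I)c1 | starting material
9 | 1-(benzyloxy)-3-iodobenzene | Ic1cccc(OCc2ccccc2)c1 | intermediate
10 | propiolic acid (prop-2-ynoic acid) | C#CC(=O)O | starting material
11 | 3-[3-(benzyloxy)phenyl]prop-2-ynoic acid, present as its DBU salt | O=C(O)C#Cc1cccc(OCc2ccccc2)c1 | intermediate (not isolated)
12 | 1-(benzyloxy)-2-{4-[(3-benzyloxyphenyl)ethynyl]phenoxy}-4-[2-(3-methoxyphenyl)ethyl]benzene | COc1cccc(CCc2ccc(OCc3ccccc3)c(Oc3ccc(C#Cc4cccc(OCc5ccccc5)c4)cc3)c2)c1 | intermediate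
13 | 2-{4-[2-(3-hydroxyphenyl)ethyl]phenoxy}-4-[2-(3-methoxyphenyl)ethyl]phenol | COc1cccc(CCc2ccc(O)c(Oc3ccc(CCc4cccc(O)c4)cc3)c2)c1 | target

Total step count: 6. Longest linear sequence: 5 steps (steps 1, 2, 3, 5, 6); step 4 is a one-step branch that joins at step 5.

Steps most likely to fail

Step 5. On heating, the arylpropiolate may be protonated and lose CO2 to the terminal alkyne faster than the slow oxidative addition of the electron-rich ring C bromide can intercept it. Exchange of aryl groups on palladium may also lead to symmetrical diarylalkynes. The fallback sets out from 9. A Sonogashira coupling with trimethylsilylacetylene (Pd(PPh3)2Cl2, CuI, Et3N, rt) should give 1-(benzyloxy)-3-[(trimethylsilyl)ethynyl]benzene F1. Methanolysis of the C–Si bond (K2CO3, MeOH, rt) should then give 1-(benzyloxy)-3-ethynylbenzene F2. A second Sonogashira coupling of F2 with 7 (Pd(PPh3)2Cl2, CuI, Et3N, DMF, 80 °C) comes back to the route at 12. The two aryl–alkyne bonds are then made in separate operations, at the cost of two more steps.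

Step 1. Transmetalation and O-arylation of the ortho-benzyloxy phenol, whose nucleophilicity is lowered by the formyl group, may be slower than protodeboronation and oxidative hydroxylation of the boronic acid, so that the coupling stalls at partial conversion. The fallback sets out from 1. Its potassium phenoxide (KOtBu, THF, 0 °C) would be arylated without copper by bis(4-bromophenyl)iodonium triflate (rt to 40 °C) through ligand coupling on trivalent iodine. This comes back to the route at 3 directly and makes no new compound (F0).

Step 6. After fast saturation of the alkyne, hydrogenolysis may stall, leaving partly benzylated material. The cause could be poisoning of the catalyst by sulfur or phosphorus traces carried over from step 5, or slow cleavage of the ring B benzyl ether that is flanked by the aryloxy group. The fallback sets out from 12. The triple bond alone would be saturated over deliberately attenuated Pd/C (H2, Pd/C, Ph2S, EtOAc, rt) to 1-(benzyloxy)-2-{4-[2-(3-benzyloxyphenyl)ethyl]phenoxy}-4-[2-(3-methoxyphenyl)ethyl]benzene F3. Both benzyl ethers would then be cleaved by a Lewis acid in the presence of a cation scavenger (BCl3, pentamethylbenzene, CH2Cl2, −78 °C), conditions that spare aryl methyl ethers, to come back to the route at the target 13.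

Further compounds
F1 | step 5 | 1-(benzyloxy)-3-[(trimethylsilyl)ethynyl]benzene | C[Si](C)(C)C#Cc1cccc(OCc2ccccc2)c1
F2 | step 5 | 1-(benzyloxy)-3-ethynylbenzene | C#Cc1cccc(OCc2ccccc2)c1
F0 | step 1 | none | none
F3 | step 6 | 1-(benzyloxy)-2-{4-[2-(3-benzyloxyphenyl)ethyl]phenoxy}-4-[2-(3-methoxyphenyl)ethyl]benzene | COc1cccc(CCc2ccc(OCc3ccccc3)c(Oc3ccc(CCc4cccc(OCc5ccccc5)c4)cc3)c2)c1
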